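**Retrosynthetic overview**

1. The enyne (C1–C4) comes last, by cross-metathesis and Colvin homologation of a C6-allyl group; both C–Br bonds come from a late double SN2 inversion of the 9,12-diol.
2. The C5–C6 bond is made by C-allylation of the anomeric fluoride of the 2,7-dioxabicyclo[4.2.2]decane core.
3. The core arises by ring expansion. In bridged acetal 20 both ring oxygens sit on C6; a 1,2-shift of O-b from C6 to C7 turns the seven-membered 1,3-dioxepane (C6, O-a, C10, C11, C12, C13, O-b) into the eight-membered 1,4-dioxocane (the same atoms plus C7) and creates the oxocane at the same time. The enabling feature is the vicinal C6(O-a)–C7(O-b) unit: C6 can be an acetal carbon whose axial C6–O-b bond lies antiperiplanar to an axial C7–OH on the oxane chair.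
4. Acetal 20 comes from glycal 18 (epoxidation, intramolecular glycosidation by C13–OH), 18 from alkynediol 17 (tungsten-catalysed cycloisomerisation), and the chain from propanal by two Brown alkoxyallylborations.
5. Ring order: oxane (step 11), then 1,3-dioxepane bridge (step 12), then oxocane and 1,4-dioxocane together (step 13).

Key step: step 13

Remark on the chemistry: locants C1–C15 follow the carbon chain of the target (C1 = alkyne CH, C15 = methyl), O-a is the oxygen between C6 and C10 and O-b the oxygen between C7 and C13; allyl methoxymethyl ether 2 is assumed to be a catalogue compound (otherwise one step from allyl alcohol and MOMCl).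

**Route**

Step 1
Reactants: 1 propanal; 2 allyl methoxymethyl ether [3-(methoxymethoxy)prop-1-ene]
Product: 4 (3R,4R)-4-(methoxymethoxy)hex-5-en-3-ol, via diisopinocampheylborinate 3 (not isolated)
Conditions: 2, s-BuLi, THF, −78 °C; (−)-Ipc2BOMe; BF3·OEt2; then 1, −78 °C → rt; NaOH, H2O2
Reagents that add atoms: none
Why: Brown alkoxyallylboration, in which the (Z)-γ-alkoxyallylborane reacts through a closed chair transition state so that the Z geometry gives the syn C12/C13 pair and the isopinocampheyl groups derived from (+)-α-pinene select the aldehyde face that gives 13R and 12R.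

Step 2
Reactants: 4
Product: 5 tert-butyl{[(3R,4R)-4-(methoxymethoxy)hex-5-en-3-yl]oxy}dimethylsilane
Conditions: TBSCl, imidazole, DMF, rt
Reagents that add atoms: tert-butyldimethylsilyl chloride, CC(C)(C)[Si](C)(C)Cl
Why: Imidazole-mediated silylation of the secondary alcohol masks C13–OH so that the aldehyde made in step 4 cannot close to a lactol; no stereocenter is touched.

Step 3
Reactants: 5
Product: 7 (3R,4R)-4-[(tert-butyldimethylsilyl)oxy]-3-(methoxymethoxy)hexan-1-ol, via B-alkyl-9-BBN adduct 6 (not isolated)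
Conditions: 9-BBN, THF, 0 °C → rt; NaOH, H2O2
Reagents that add atoms: hydrogen peroxide, OO
Why: Hydroboration–oxidation, in which the bulky borane places boron on the terminal carbon of the monosubstituted alkene (anti-Markovnikov) and oxidation with retention gives the primary alcohol without touching a stereocenter.

Step 4
Reactants: 7
Product: 8 (3R,4R)-4-[(tert-butyldimethylsilyl)oxy]-3-(methoxymethoxy)hexanal
Conditions: Dess–Martin periodinane, CH2Cl2, 0 °C → rt
Reagents that add atoms: none
Why: Dess–Martin oxidation converts the primary alcohol into the aldehyde under near-neutral conditions that should not eliminate the β-alkoxy group.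

Step 5
Reactants: 8; 2
Product: 10 (3R,4R,6R,7R)-7-[(tert-butyldimethylsilyl)oxy]-3,6-bis(methoxymethoxy)non-1-en-4-ol, via diisopinocampheylborinate 9 (not isolated)
Conditions: 2, s-BuLi, THF, −78 °C; (−)-Ipc2BOMe; BF3·OEt2; then 8, −78 °C → rt; NaOH, H2O2
Reagents that add atoms: none
Why: A second Brown alkoxyallylboration with the same borane, where reagent control through the chair transition state should override the remote β-stereocenter and give the syn 9R,10R unit (C10 carbinol free, C9 oxygen already protected).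

Step 6
Reactants: 10
Product: 11 (3R,4R,6R,7R)-4,7-bis[(tert-butyldimethylsilyl)oxy]-3,6-bis(methoxymethoxy)non-1-ene
Conditions: TBSOTf, 2,6-lutidine, CH2Cl2, −78 → 0 °C
Reagents that add atoms: tert-butyldimethylsilyl trifluoromethanesulfonate, CC(C)(C)[Si](C)(C)OS(=O)(=O)C(F)(F)F
Why: Silyl triflate silylation caps the hindered C10 hydroxyl so that the next aldehyde stays open-chain; the MOM ethers tolerate the buffered conditions.

Step 7
Reactants: 11
Product: 13 (3R,4R,6R,7R)-4,7-bis[(tert-butyldimethylsilyl)oxy]-3,6-bis(methoxymethoxy)nonan-1-ol, via B-alkyl-9-BBN adduct 12 (not isolated)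
Conditions: 9-BBN, THF, 0 °C → rt; NaOH, H2O2
Reagents that add atoms: hydrogen peroxide, OO
Why: Anti-Markovnikov hydroboration–oxidation of the terminal vinyl group as in step 3, with no stereocenter formed.

Step 8
Reactants: 13
Product: 14 (3R,4R,6R,7R)-4,7-bis[(tert-butyldimethylsilyl)oxy]-3,6-bis(methoxymethoxy)nonanal
Conditions: Dess–Martin periodinane, CH2Cl2, 0 °C → rt
Reagents that add atoms: none
Why: Dess–Martin oxidation of the primary alcohol to the aldehyde under mild conditions compatible with silyl and MOM ethers.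

Step 9
Reactants: 14; 15 dimethyl (1-diazo-2-oxopropyl)phosphonate
Product: 16 (4R,5R,7R,8R)-5,8-bis[(tert-butyldimethylsilyl)oxy]-4,7-bis(methoxymethoxy)dec-1-yne
Conditions: K2CO3, MeOH, 0 °C → rt
Reagents that add atoms: none
Why: Ohira–Bestmann (Seyferth–Gilbert) homologation converts the aldehyde into the terminal alkyne, adding C6, under base mild enough for an aldehyde with an α-methylene and a β-alkoxy group.

Step 10
Reactants: 16
Product: 17 (4R,5R,7R,8R)-4,7-bis(methoxymethoxy)dec-1-yne-5,8-diol
Conditions: TBAF, THF, rt → 45 °C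
Reagents that add atoms: none
Why: Fluoride desilylation frees the C10 and C13 hydroxyls while MOM ethers and the alkyne are inert.

Step 11
Reactants: 17
Product: 18 (2R,3R)-1-[(2R,3R)-3-(methoxymethoxy)-3,4-dihydro-2H-pyran-2-yl]-2-(methoxymethoxy)pentan-3-ol
Conditions: W(CO)6 (cat.), Et3N, THF, hν (350 nm), 55 °C
Reagents that add atoms: none
Why: Endo-selective alkynol cycloisomerisation through a tungsten vinylidene, in which the C10 hydroxyl adds to the vinylidene carbon C6 to close the six-membered enol ether (6-endo); C13–OH is too remote, the C9 oxygen is capped, and no stereocenter is touched.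

Step 12
Reactants: 18
Product: 20 (1R,3R,4R,6R,7R,9R)-3-ethyl-4,7-bis(methoxymethoxy)-2,10-dioxabicyclo[4.3.1]decan-9-ol, via glycal epoxide 19 (not isolated)
Conditions: DMDO, acetone/CH2Cl2, −78 → 0 °C; evaporate; ZnCl2 (cat.), CH2Cl2 (0.005 M), −40 °C → rt
Reagents that add atoms: dimethyldioxirane, CC1(C)OO1
Why: Glycal epoxidation followed by intramolecular glycosidation of the 1,2-anhydro sugar: DMDO should add to the enol-ether face opposite the C9 OMOM group and the C10 side chain, and the tethered C13 hydroxyl opens the epoxide at the anomeric carbon C6 with inversion (trans-diaxial opening), which fixes C6 and the axial 7R hydroxyl and closes the seven-membered 1,3-dioxepane.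

Step 13
Reactants: 20
Product: 23 (1S,3R,4R,6R,8R,10R)-3-ethyl-8-fluoro-4,10-bis(methoxymethoxy)-2,7-dioxabicyclo[4.2.2]decane, via aminodifluorosulfane ester 21 (not isolated), via bridged oxonium ion 22 (not isolated)
Conditions: DAST, CH2Cl2, −40 °C → rt
Reagents that add atoms: diethylaminosulfur trifluoride, CCN(CC)S(F)(F)F
Why: DAST converts the axial C7 hydroxyl into the aminodifluorosulfane ester 21; because the chair of the bridged acetal holds the C6–O-b bond axial and antiperiplanar to the C7–O leaving group, O-b displaces it from the rear to give the oxiranium-type oxonium ion 22, which fluoride opens at C6, the carbon that O-a stabilises as an oxocarbenium ion. The closest known reaction type is the DAST-induced 1,2-shift of the anomeric oxygen to C2 in trans-diaxial 2-hydroxy glycosides and in 1,6-anhydrohexopyranoses, which gives rearranged (anhydro) glycosyl fluorides. Both eight-membered rings are closed by this 1,2-shift, that is by a 3-exo-tet attack of O-b on C7 followed by C6–O-b cleavage, so the 1,3-dioxepane C6–O-a–C10–C11–C12–C13–O-b becomes the 1,4-dioxocane by insertion of C7 and the oxocane O-b–C7–C8–C9–C10–C11–C12–C13 appears without any direct eight-membered cyclisation. C7 is set by stereospecific inversion (7R alcohol to 7S ether), and fluoride enters C6 anti to the shifted oxygen, a centre that is re-ionised in step 14 and is therefore uncritical. The step needs migration of the bridging oxygen rather than of the oxane oxygen (ring contraction) or direct SN2 fluorination; the locked trans-diaxial geometry places only the C6–O-b bond anti to the leaving group, and substitution next to an axial anomeric oxygen is intrinsically slow.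

Step 14
Reactants: 23; 24 allyltrimethylsilane
Product: 25 (1S,3R,4R,6R,8R,10R)-3-ethyl-4,10-bis(methoxymethoxy)-8-(prop-2-en-1-yl)-2,7-dioxabicyclo[4.2.2]decane
Conditions: BF3·OEt2, CH2Cl2, −78 → −20 °C
Reagents that add atoms: none
Why: Hosomi–Sakurai-type C-glycosylation of a glycosyl fluoride, in which BF3 abstracts fluoride (either C6 epimer of 23 converges on the same oxocarbenium ion) and the allylsilane should attack C6 anti to the adjacent C7–O-b bond, on the face of the C8–C9 bridge and away from the four-atom bridge, which sets 6R.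

Step 15
Reactants: 25
Product: 26 (1S,3R,4R,6R,8R,10R)-3-ethyl-8-(prop-2-en-1-yl)-2,7-dioxabicyclo[4.2.2]decane-4,10-diol
Conditions: HCl (aq., cat.), MeOH, 50 °C
Reagents that add atoms: none
Why: Acid-catalysed transacetalisation removes both MOM groups as dimethoxymethane, while the dialkyl ether bridges and the terminal alkene are inert and no stereocenter is touched.

Step 16
Reactants: 26
Product: 27 (1S,3R,4S,6R,8R,10S)-4,10-dibromo-3-ethyl-8-(prop-2-en-1-yl)-2,7-dioxabicyclo[4.2.2]decane
Conditions: CBr4, P(n-C8H17)3, toluene, 70 °C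
Reagents that add atoms: tetrabromomethane, BrC(Br)(Br)Br
Why: Appel-type bromination, in which each alkoxyphosphonium ion is displaced by bromide in an SN2 reaction with inversion (9R to 9S, 12R to 12S); these are the usual conditions for β-alkoxy secondary alcohols in halogenated medium-ring ethers, and the eclipsed C9–C10 bond of the bicycle keeps O-a from lying anti to the C9 leaving group.

Step 17
Reactants: 27; 28 (E)-but-2-enal (crotonaldehyde)
Product: 29 (2E)-4-[(1S,3R,4S,6R,8R,10S)-4,10-dibromo-3-ethyl-2,7-dioxabicyclo[4.2.2]decan-8-yl]but-2-enal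
Conditions: 28 (excess), second-generation Grubbs catalyst RuCl2(=CHPh)(PCy3)(H2IMes) (cat.), CH2Cl2, 40 °C
Reagents that add atoms: none
Why: Olefin cross-metathesis between the terminal alkene and excess crotonaldehyde releases propene and should give the conjugated enal with the thermodynamically favoured E geometry, the secondary bromides and ethers being inert to the ruthenium carbene.

Step 18
Reactants: 29; 30 (trimethylsilyl)diazomethane
Product: 31 (1S,3R,4S,6R,8R,10S)-4,10-dibromo-3-ethyl-8-[(2E)-pent-2-en-4-yn-1-yl]-2,7-dioxabicyclo[4.2.2]decane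
Conditions: 30, LiN(i-Pr)2, THF, −78 → 0 °C
Reagents that add atoms: none
Why: Colvin rearrangement, in which lithiated (trimethylsilyl)diazomethane adds to the aldehyde, Peterson-type loss of lithium trimethylsilanolate and N2 gives an alkylidene carbene, and its 1,2-hydrogen shift delivers the terminal alkyne with the E alkene retained; at −78 °C the base should not eliminate the secondary bromides.

**Compound list**

1 | propanal | CCC=O | starting material
2 | allyl methoxymethyl ether, 3-(methoxymethoxy)prop-1-ene | C=CCOCOC | starting material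
3 | (3R,4R)-4-(methoxymethoxy)hex-5-en-3-yl diisopinocampheylborinate | CC[C@@H](OB([C@@H]1C[C@@H]2C[C@H]([C@H]1C)C2(C)C)[C@@H]1C[C@@H]2C[C@H]([C@H]1C)C2(C)C)[C@H](OCOC)C=C | intermediate
4 | (3R,4R)-4-(methoxymethoxy)hex-5-en-3-ol | CC[C@@H](O)[C@H](OCOC)C=C | intermediate
5 | tert-butyl{[(3R,4R)-4-(methoxymethoxy)hex-5-en-3-yl]oxy}dimethylsilane | CC[C@@H](O[Si](C)(C)C(C)(C)C)[C@H](OCOC)C=C | intermediate
6 | 9-{(3R,4R)-4-[(tert-butyldimethylsilyl)oxy]-3-(methoxymethoxy)hexyl}-9-borabicyclo[3.3.1]nonane | CC[C@@H](O[Si](C)(C)C(C)(C)C)[C@H](OCOC)CCB1C2CCCC1CCC2 | intermediate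
7 | (3R,4R)-4-[(tert-butyldimethylsilyl)oxy]-3-(methoxymethoxy)hexan-1-ol | CC[C@@H](O[Si](C)(C)C(C)(C)C)[C@H](OCOC)CCO | intermediate
8 | (3R,4R)-4-[(tert-butyldimethylsilyl)oxy]-3-(methoxymethoxy)hexanal | CC[C@@H](O[Si](C)(C)C(C)(C)C)[C@H](OCOC)CC=O | intermediate
9 | (3R,4R,6R,7R)-7-[(tert-butyldimethylsilyl)oxy]-3,6-bis(methoxymethoxy)non-1-en-4-yl diisopinocampheylborinate | CC[C@@H](O[Si](C)(C)C(C)(C)C)[C@H](OCOC)C[C@@H](OB([C@@H]1C[C@@H]2C[C@H]([C@H]1C)C2(C)C)[C@@H]1C[C@@H]2C[C@H]([C@H]1C)C2(C)C)[C@H](OCOC)C=C | intermediate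
10 | (3R,4R,6R,7R)-7-[(tert-butyldimethylsilyl)oxy]-3,6-bis(methoxymethoxy)non-1-en-4-ol | CC[C@@H](O[Si](C)(C)C(C)(C)C)[C@H](OCOC)C[C@@H](O)[C@H](OCOC)C=C | intermediate
11 | (3R,4R,6R,7R)-4,7-bis[(tert-butyldimethylsilyl)oxy]-3,6-bis(methoxymethoxy)non-1-ene | CC[C@@H](O[Si](C)(C)C(C)(C)C)[C@H](OCOC)C[C@@H](O[Si](C)(C)C(C)(C)C)[C@H](OCOC)C=C | intermediate
12 | 9-{(3R,4R,6R,7R)-4,7-bis[(tert-butyldimethylsilyl)oxy]-3,6-bis(methoxymethoxy)nonyl}-9-borabicyclo[3.3.1]nonane | CC[C@@H](O[Si](C)(C)C(C)(C)C)[C@H](OCOC)C[C@@H](O[Si](C)(C)C(C)(C)C)[C@H](OCOC)CCB1C2CCCC1CCC2 | intermediate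
13 | (3R,4R,6R,7R)-4,7-bis[(tert-butyldimethylsilyl)oxy]-3,6-bis(methoxymethoxy)nonan-1-ol | CC[C@@H](O[Si](C)(C)C(C)(C)C)[C@H](OCOC)C[C@@H](O[Si](C)(C)C(C)(C)C)[C@H](OCOC)CCO | intermediate
14 | (3R,4R,6R,7R)-4,7-bis[(tert-butyldimethylsilyl)oxy]-3,6-bis(methoxymethoxy)nonanal | CC[C@@H](O[Si](C)(C)C(C)(C)C)[C@H](OCOC)C[C@@H](O[Si](C)(C)C(C)(C)C)[C@H](OCOC)CC=O | intermediate
15 | dimethyl (1-diazo-2-oxopropyl)phosphonate (Ohira–Bestmann reagent) | COP(=O)(OC)C(=[N+]=[N-])C(C)=O | starting material
16 | (4R,5R,7R,8R)-5,8-bis[(tert-butyldimethylsilyl)oxy]-4,7-bis(methoxymethoxy)dec-1-yne | CC[C@@H](O[Si](C)(C)C(C)(C)C)[C@H](OCOC)C[C@@H](O[Si](C)(C)C(C)(C)C)[C@H](OCOC)CC#C | intermediate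
17 | (4R,5R,7R,8R)-4,7-bis(methoxymethoxy)dec-1-yne-5,8-diol | C#CC[C@@H](OCOC)[C@H](O)C[C@@H](OCOC)[C@H](O)CC | intermediate
18 | (2R,3R)-1-[(2R,3R)-3-(methoxymethoxy)-3,4-dihydro-2H-pyran-2-yl]-2-(methoxymethoxy)pentan-3-ol | C1=CO[C@H](C[C@@H](OCOC)[C@H](O)CC)[C@H](OCOC)C1 | intermediate
19 | (2R,3R)-2-(methoxymethoxy)-1-[(1S,3R,4R,6R)-4-(methoxymethoxy)-2,7-dioxabicyclo[4.1.0]heptan-3-yl]pentan-3-ol (C6–C7 epoxide on the face opposite the C9 and C10 substituents) | CC[C@@H](O)[C@H](OCOC)C[C@H]1O[C@@H]2O[C@@H]2C[C@H]1OCOC | intermediate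
20 | (1R,3R,4R,6R,7R,9R)-3-ethyl-4,7-bis(methoxymethoxy)-2,10-dioxabicyclo[4.3.1]decan-9-ol (bridged acetal; C6–O-b axial, C7–OH axial and trans) | O[C@@H]1C[C@@H](OCOC)[C@H]2C[C@@H](OCOC)[C@@H](CC)O[C@@H]1O2 | intermediate
21 | 9-O-[(diethylamino)difluorosulfanyl] derivative of 20 | CCN(CC)S(F)(F)O[C@@H]1C[C@@H](OCOC)[C@H]2C[C@@H](OCOC)[C@@H](CC)O[C@@H]1O2 | intermediate
22 | bridged trialkyloxonium ion with O-b bonded to C6, C7 and C13 (fluoride as counter-ion) | CC[C@@H]1[C@H](OCOC)C[C@H]2O[C@@H]3[C@H](C[C@H]2OCOC)[O+]13.[F-] | intermediate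
23 | (1S,3R,4R,6R,8R,10R)-3-ethyl-8-fluoro-4,10-bis(methoxymethoxy)-2,7-dioxabicyclo[4.2.2]decane | F[C@H]1O[C@@H]2C[C@@H](OCOC)[C@@H](CC)O[C@H]1C[C@H]2OCOC | intermediate
24 | allyltrimethylsilane | C=CC[Si](C)(C)C | starting material
25 | (1S,3R,4R,6R,8R,10R)-3-ethyl-4,10-bis(methoxymethoxy)-8-(prop-2-en-1-yl)-2,7-dioxabicyclo[4.2.2]decane | C=CC[C@H]1O[C@@H]2C[C@@H](OCOC)[C@@H](CC)O[C@H]1C[C@H]2OCOC | intermediate
26 | (1S,3R,4R,6R,8R,10R)-3-ethyl-8-(prop-2-en-1-yl)-2,7-dioxabicyclo[4.2.2]decane-4,10-diol | C=CC[C@H]1O[C@@H]2C[C@@H](O)[C@@H](CC)O[C@H]1C[C@H]2O | intermediate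
27 | (1S,3R,4S,6R,8R,10S)-4,10-dibromo-3-ethyl-8-(prop-2-en-1-yl)-2,7-dioxabicyclo[4.2.2]decane | C=CC[C@H]1O[C@@H]2C[C@H](Br)[C@@H](CC)O[C@H]1C[C@@H]2Br | intermediate
28 | (E)-but-2-enal (crotonaldehyde) | C/C=C/C=O | starting material
29 | (2E)-4-[(1S,3R,4S,6R,8R,10S)-4,10-dibromo-3-ethyl-2,7-dioxabicyclo[4.2.2]decan-8-yl]but-2-enal | O=C/C=C/C[C@H]1O[C@@H]2C[C@H](Br)[C@@H](CC)O[C@H]1C[C@@H]2Br | intermediate
30 | (trimethylsilyl)diazomethane | C[Si](C)(C)C=[N+]=[N-] | starting material
31 | (1S,3R,4S,6R,8R,10S)-4,10-dibromo-3-ethyl-8-[(2E)-pent-2-en-4-yn-1-yl]-2,7-dioxabicyclo[4.2.2]decane | C#C/C=C/C[C@H]1O[C@@H]2C[C@H](Br)[C@@H](CC)O[C@H]1C[C@@H]2Br | target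

**Step count and risks**

Total step count: 18. Longest linear sequence: 18 steps (from propanal 1).

Steps most likely to fail:

1. Step 13. The 1,2-shift may be outrun by direct fluoride substitution or elimination at C7, or the oxane oxygen may migrate instead (ring contraction). Fallback: setting out from 20, esterification with chloromethanesulfonyl chloride and 2,6-lutidine gives the C7 sulfonate (1R,3R,4R,6R,7R,9R)-3-ethyl-4,7-bis(methoxymethoxy)-2,10-dioxabicyclo[4.3.1]decan-9-yl chloromethanesulfonate F1. Solvolysis of F1 with Zn(OAc)2 in aqueous acetic acid at 50–80 °C (sulfonate-based rearrangement–ring expansion with acetate capture, no nucleophilic halide present) should give the ring-expanded anomeric acetate (1S,3R,4R,6R,8R,10R)-3-ethyl-4,10-bis(methoxymethoxy)-2,7-dioxabicyclo[4.2.2]decan-8-yl acetate F2. Treatment of F2 with allyltrimethylsilane 24 and BF3·OEt2 comes back to the route at 25.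

2. Step 12. Intermolecular opening of the epoxide (oligomerisation) or attack by the C12 MOM oxygen may outcompete the seven-membered ring closure, and facial selectivity of the epoxidation may erode. Fallback: setting out from 18, dihydroxylation with OsO4 (cat.) and NMO on the same, less hindered face gives the lactol (2S,3R,5R,6R)-6-[(2R,3R)-3-hydroxy-2-(methoxymethoxy)pentyl]-5-(methoxymethoxy)oxane-2,3-diol F3. Camphorsulfonic acid with 4 Å molecular sieves in dilute CH2Cl2 then effects a thermodynamic intramolecular glycosidation, in which the axial O-b is favoured by the anomeric effect and the C7 hydroxyl stays trans to it, and comes back to the route at 20.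

3. Step 16. The double inversion may stall at the hindered C9 position or be diverted into elimination or into retention through participation of a ring oxygen. Fallback: setting out from 26, chloromethanesulfonyl chloride and pyridine give the isolable bis-sulfonate (1S,3R,4R,6R,8R,10R)-3-ethyl-8-(prop-2-en-1-yl)-2,7-dioxabicyclo[4.2.2]decane-4,10-diyl bis(chloromethanesulfonate) F4. Displacement of F4 with LiBr in DMF at 40–60 °C (discrete SN2 on a sulfonate, without phosphonium salts or acid) comes back to the route at 27.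

**Further compounds**

F1 | step 13 | (1R,3R,4R,6R,7R,9R)-3-ethyl-4,7-bis(methoxymethoxy)-2,10-dioxabicyclo[4.3.1]decan-9-yl chloromethanesulfonate | ClCS(=O)(=O)O[C@@H]1C[C@@H](OCOC)[C@H]2C[C@@H](OCOC)[C@@H](CC)O[C@@H]1O2
F2 | step 13 | (1S,3R,4R,6R,8R,10R)-3-ethyl-4,10-bis(methoxymethoxy)-2,7-dioxabicyclo[4.2.2]decan-8-yl acetate | CC(=O)O[C@H]1O[C@@H]2C[C@@H](OCOC)[C@@H](CC)O[C@H]1C[C@H]2OCOC
F3 | step 12 | (2S,3R,5R,6R)-6-[(2R,3R)-3-hydroxy-2-(methoxymethoxy)pentyl]-5-(methoxymethoxy)oxane-2,3-diol | CC[C@@H](O)[C@H](OCOC)C[C@H]1O[C@H](O)[C@H](O)C[C@H]1OCOC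
F4 | step 16 | (1S,3R,4R,6R,8R,10R)-3-ethyl-8-(prop-2-en-1-yl)-2,7-dioxabicyclo[4.2.2]decane-4,10-diyl bis(chloromethanesulfonate) | C=CC[C@H]1O[C@@H]2C[C@@H](OS(=O)(=O)CCl)[C@@H](CC)O[C@H]1C[C@H]2OS(=O)(=O)CCl
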